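Friday's run leaves a leftover: 3.1% of J still stands at 25.0 h, and I want to know what it means for a flask read at 2.0 d.

| flask | J | Z | remark | time |
|---|---|---|---|---|
| Friday's | 41 mM | 0.041 mM | the very flask that is asked about, followed so far |  |
| Saturday's | 20 mM | 0.041 mM | run made earlier |  |
| flask | 41 mM | 0.0410 mM |  | 2.0 d |

| run | time / h | J / % | D / % |
|---|---|---|---|
| Friday's | 1.33 | 82.1 | 8.3 |
| Friday's | 4.00 | 56.5 | 20.3 |
| Friday's | 6.00 | 42.6 | 28.8 |
| Friday's | 10.0 | 18.5 | 40.5 |
| Friday's | 15.0 | 7.7 | 48.0 |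
| Friday's | 20.0 | 2.9 | 51.1 |
| Friday's | 25.0 | 3.1 | 53.1 |
| Saturday's | 3.00 | 65.4 | 18.0 |
| Saturday's | 6.00 | 40.9 | 30.5 |
| Saturday's | 8.00 | 29.9 | 33.8 |
| Saturday's | 12.0 | 14.8 | 41.0 |
| Saturday's | 15.0 | 8.2 | 47.1 |
| Saturday's | 20.0 | 4.3 | 52.0 |

(scatter of a reading: 1 percentage point)

* part of the J that has reacted at 2.0 d
* pH of the solution at 2.0 d

- Z is the free proton; pH is minus the decimal logarithm of its molar concentration
- what has gone from J into another species counts as reacted, even if it can come back

I follow one molecule of J. Its chance per hour of leaving, k, the apparent first-order rate constant, reads 0.172 h⁻¹ on Friday's readings. Saturday's run, with 20 mM of J, reads about the same, 0.173 h⁻¹. So I reckon that 0.0261% of J survives to 2.0 d, which puts c at >99.9%. No reading shows Z, so I give no pH of my own.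

The forecast gives c = 98.5% (96% to 99.9%), below my figure, and pH 4.38 (4.2 to 4.45): “Z is only 0.1% of J and appears to be a catalyst, so it stays near 0.041 mM”.

The flask gives c = 99.3% and pH 3.70, with Z at 490% of its charge.

    J + L ⇌ G, settled at all times (K = 7200 M⁻¹)
    L ⇌ Q + Z, settled at all times (K = 4.00 × 10⁻⁶ M)
    J + Z → L + Z + D (k = 1460 M⁻¹ h⁻¹)
    J → L + D (k = 0.0111 h⁻¹)

In this flask, J + Z → L + Z + D uses J 5.4 times as fast as J → L + D just after the start. At 2.00 d that ratio stands at 26. In this flask k leaves 1.61% of J at 1.00 d, where the flask holds 2.00%, and at 2.0 d the flask holds more unbound J than k leaves, 0.69% against 0.0261%. In the neighbour flask, this same flask read at 12 h, k leaves 12.7% of J, and that flask holds 13.5%.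

The numbers in the tables stem from a simulated flask from invented constants, and the scatter is random.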